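Before more catalyst goes into a recipe, the earlier runs can price what it buys.

| flask | substrate | coupling partner | free catalyst | remark | time |
|---|---|---|---|---|---|
| teal | 0.016 M | 0.10 M | 55 µM | run made earlier |  |
| violet | 0.058 M | 0.10 M | 55 µM | run made earlier |  |
| red | 0.050 M | 0.10 M | 110 µM | run made earlier |  |
| larch | 0.025 M | 0.150 M | 55 µM |  | 30 min |
| birch | 0.050 M | 0.100 M | 55 µM |  | 30 min |
| maple | 0.050 M | 0.100 M | 150 µM |  | 30 min |
| alder | 0.012 M | 0.0300 M | 120 µM |  | 30 min |

| run | time / min | product / % |
|---|---|---|
| teal | 1.50 | 2 |
| teal | 2.50 | 2 |
| teal | 4.00 | 3 |
| teal | 6.00 | 8 |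
| teal | 10.0 | 8 |
| teal | 15.0 | 9 |
| teal | 20.0 | 15 |
| violet | 1.00 | 1 |
| violet | 3.00 | 3 |
| violet | 6.00 | 5 |
| violet | 10.0 | 10 |
| violet | 12.0 | 8 |
| violet | 15.0 | 8 |
| violet | 20.0 | 14 |
| red | 4.00 | 7 |
| red | 8.00 | 13 |
| red | 12.0 | 18 |
| red | 15.0 | 17 |
| red | 20.0 | 21 |

(standard deviation of a reading: 1.5 percentage points)

- all flasks from highest to lowest amount of product, in percent of the substrate charged, at 30 min (larch / birch / maple / alder)
- the amount of product, in percent of the substrate charged of the flask you put first, at 30 min
- the amount of product, in percent of the substrate charged of the flask you put last, at 30 min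

Teal and violet read 15% and 14% at 20.0 min with substrate charges 3.62-fold apart, so within these readings the reaction looks pseudo-first-order in substrate, and the natural measure of progress is the load, −ln(fraction of substrate left). My own reckoning assumes that catalyst dies in pairs and so takes as its clock the dose, catalyst charge times time. The readings can test this. Red, with twice the catalyst, reaches at 10.0 min the dose that teal and violet have at 20.0 min, and its readings on either side of that time average 15.5% against 14.5% for their last readings, within the scatter of 1.5 percentage points.

The load read from these scattered readings is 0.157 at the lower dose and 0.236 at red's last reading, one doubling later. That difference, 0.0791, is the gain per doubling of dose. Maple lies 1.03 doublings beyond red's last reading. Repeating the ratio of the loads gives 30.2%, but that is the weak link: on the assumption of death in pairs, the load at large dose grows by a constant sum per doubling, not a constant factor. Adding the gain instead gives maple 27.2%. Taking the load as proportional to partner, birch comes to 18.4%, larch to 26.2% and alder to 8.38%.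

The forecast reads maple > larch > birch > alder, with 32% first and 9% last, and says: “Partner was never varied, so I assume first order, which is the main uncertainty”. Its maple stands higher than the reckoning above.

The flasks give maple > larch > birch > alder, with maple 26.1%, larch 23.7%, birch 15.4% and alder 8.79%. The forecast's 32%, which is what first order to completion through the last reading of the red run gives, lies 5.9 points above maple; the gain of 0.0791 per doubling put maple 1.1 points above.

    coupling partner + catalyst intermediate A ⇌ catalyst intermediate B (K = 22.0 M⁻¹, k = 16.0 M⁻¹ s⁻¹)
    coupling partner ⇌ dormant form (K = 0.480, k = 0.00110 s⁻¹)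
    2 free catalyst → spent catalyst (k = 6.70 M⁻¹ s⁻¹)
    catalyst intermediate C → free catalyst + product (k = 4.10 s⁻¹)
    catalyst intermediate B ⇌ released group + catalyst intermediate C (K = 0.00580 M, k = 21.0 s⁻¹)
    coupling partner + released group ⇌ idle adduct, settled at all times (K = 1100 M⁻¹)
    substrate + free catalyst ⇌ catalyst intermediate A (K = 2.70 M⁻¹, k = 600 M⁻¹ s⁻¹)

In maple the first half-life of free catalyst by the pairing step alone, reckoned from its charge, is 8.29 min, shorter than the 30 min run. At 30.0 min free catalyst in maple stands at 23.6% and spent catalyst at 73.5% of the catalyst charged.

The neighbour of maple with 0.25 M of partner has maple's dose, so with the load again taken as proportional to partner the gain scales to 0.198 per doubling and the reckoning gives 54.8%. That flask gives 53.7%.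

(The numbers in the tables come from a simulation with made-up constants; the scatter is artificial.)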